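The target's carbocycle (C4a, C5, C6, C7, C8, C8a) has its two oxygens on C7 and C8a, on either side of the methyl-bearing C8, which is the substitution of a 2-methylcyclohexane-1,3-dione. C8a, C4a, C5 and the 2-hydroxypropyl arm together are the six carbons of (S)-parasorbic acid. The route therefore annulates 3-pentanone onto this lactone: conjugate addition forms C5–C6, and Claisen attack of the second α-carbon on the lactone carbonyl forms C8–C8a, closing the carbocycle and releasing the (S)-carbinol in one flask. The precursor is the six-membered α,β-unsaturated lactone from ring-closing metathesis. Dehydrogenation, formylation at C4a and a pyranone-based coumarin annulation complete the target.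

Key step: step 4

Remark: compounds 8–10 are carried as mixtures of ring diastereomers and keto–enol tautomers, because those centres vanish at step 6; only the carbinol configuration is drawn.
Remark: the pyranone partner is the 6-(2-silyloxypropyl)-4-hydroxy-2-pyranone 19, since only it leaves the six-carbon 1,3-diketone chain needed for the dihydropyranone; the arm carbinol is silylated before aromatisation so that it cannot close onto the ortho-formyl group of 13.

Step 1
Reactants: 1 (S)-propylene oxide
Product: 2 (2S)-pent-4-en-2-ol
Conditions: CH2=CHMgBr, CuI (10 mol %), THF, −30 → 0 °C; then cold 1 M HCl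
Reagents that add atoms: vinylmagnesium bromide, C=C[Mg]Br
Why: Copper-catalysed Grignard opening of a terminal epoxide (SN2 at the unsubstituted carbon) does not touch the stereocentre, so the (S)-configuration of 1 is carried into the homoallylic alcohol.

Step 2
Reactants: 2 (2S)-pent-4-en-2-ol; 3 acryloyl chloride
Product: 4 (2S)-pent-4-en-2-yl prop-2-enoate
Conditions: Et3N, DMAP (5 mol %), CH2Cl2, 0 °C
Reagents that add atoms: none
Why: Standard acylation of a secondary alcohol by an acid chloride with amine base and DMAP as acyl-transfer catalyst, run cold to keep the acrylate from polymerising.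

Step 3
Reactants: 4 (2S)-pent-4-en-2-yl prop-2-enoate
Product: 5 (S)-parasorbic acid [(6S)-6-methyl-5,6-dihydro-2H-pyran-2-one]
Conditions: second-generation Grubbs catalyst (2 mol %), CH2Cl2 (0.01 M), 40 °C
Reagents that add atoms: none
Why: Ring-closing metathesis of a homoallylic acrylate to a six-membered α,β-unsaturated lactone is routine with this catalyst, dilution suppresses dimerisation and loss of ethene drives it, and the stereocentre is remote from the reacting alkenes.

Step 4
Reactants: 5 (S)-parasorbic acid; 6 3-pentanone
Product: 9 5-[(2S)-2-hydroxypropyl]-2,4-dimethylcyclohexane-1,3-dione, via lithium pent-2-en-3-olate 7 (not isolated), via keto lactone enolate 8 (not isolated)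
Conditions: 6 (1.2 equiv), LDA (1.15 equiv), THF, −78 °C; 5 added slowly, −78 → −40 °C; KOt-Bu (1.2 equiv), −40 °C → rt; then 1 M HCl
Reagents that add atoms: none
Why: The preformed lithium enolate 7 adds through its α-carbon to C4 of the lactone (the future coumarin C5) to give the lactone enolate of 8; KOt-Bu then equilibrates the enolates, the one on the untouched ethyl arm attacks the lactone carbonyl, and the bridged tetrahedral intermediate collapses by acyl–oxygen cleavage to the side-chain alkoxide and the 1,3-dione, which is deprotonated at once. This is the Michael–Claisen annulation by which ketone enolates and α,β-unsaturated esters give cyclohexane-1,3-diones, with the lactone serving as the ester so that its alkoxide leaving group stays in the molecule. The carbocycle closes in a 6-(enolendo)-exo-trig mode, the only Claisen closure open to 8, because the other ketone enolate could only form a four-membered ring. The ring centres at C4 and C5 of 9 (C2 is enolised) form without control under equilibrating base and are deleted at step 6, whereas the (S)-carbinol is untouched because its C–O bond is never broken. The step needs 1,4-addition to outrun carbonyl attack and γ-deprotonation of 5 (which would open it to sorbate): the s-trans enoate locked in the ring, the low temperature and slow addition of 5 to a slight excess of enolate should secure this, formation of the stabilised dione enolate pulls the equilibria forward, and the symmetry of 3-pentanone removes any regiochemical question.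

Step 5
Reactants: 9 5-[(2S)-2-hydroxypropyl]-2,4-dimethylcyclohexane-1,3-dione
Product: 10 5-[(2S)-2-(tert-butyldimethylsilyloxy)propyl]-2,4-dimethylcyclohexane-1,3-dione
Conditions: TBSCl (1.5 equiv), imidazole, DMF, rt; aq. citric acid work-up
Reagents that add atoms: tert-butyldimethylsilyl chloride, CC(C)(C)[Si](C)(C)Cl
Why: Imidazole-mediated silylation of the secondary alcohol, in which the acidic dione enol is silylated only reversibly and any enol silyl ether is cleaved by the mildly acidic aqueous work-up, so the silyl group should end on the carbinol alone.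

Step 6
Reactants: 10 5-[(2S)-2-(tert-butyldimethylsilyloxy)propyl]-2,4-dimethylcyclohexane-1,3-dione
Product: 11 5-[(2S)-2-(tert-butyldimethylsilyloxy)propyl]-2,4-dimethylbenzene-1,3-diol
Conditions: Pd/C (10 wt %), mesitylene, 165 °C, N2 sweep
Reagents that add atoms: none
Why: Catalytic dehydrogenation of a cyclohexane-1,3-dione over Pd/C with loss of one H2 gives the resorcinol, driven by aromatisation, and removes all ring stereocentres, while the silyl ether is inert under these neutral aprotic conditions.

Step 7
Reactants: 11 5-[(2S)-2-(tert-butyldimethylsilyloxy)propyl]-2,4-dimethylbenzene-1,3-diol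
Product: 13 2,4-dihydroxy-3,5-dimethyl-6-[(2S)-2-(tert-butyldimethylsilyloxy)propyl]benzaldehyde, via aryl iminium chloride 12 (not isolated)
Conditions: (COCl)2, DMF, MeCN, −15 °C; 11, −15 → 0 °C; then aq. NaOAc, rt
Reagents that add atoms: N,N-dimethylformamide, CN(C)C=O; water, O
Why: Vilsmeier–Haack formylation attacks the only unsubstituted ring carbon, which is para to one hydroxyl and ortho to the other, and buffered hydrolysis of iminium salt 12 gives the aldehyde, while the secondary silyl ether should survive the cold, brief exposure.

Step 8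
Reactants: 14 methyl (3R)-3-hydroxybutanoate
Product: 15 methyl (3R)-3-(tert-butyldimethylsilyloxy)butanoate
Conditions: TBSCl, imidazole, CH2Cl2, rt
Reagents that add atoms: tert-butyldimethylsilyl chloride, CC(C)(C)[Si](C)(C)Cl
Why: Routine imidazole-mediated silylation of a secondary alcohol, in which the stereocentre is not involved.

Step 9
Reactants: 15 methyl (3R)-3-(tert-butyldimethylsilyloxy)butanoate; 16 methyl acetoacetate
Product: 18 methyl (7R)-7-(tert-butyldimethylsilyloxy)-3,5-dioxooctanoate, via dilithio acetoacetate dianion 17 (not isolated)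
Conditions: 16 (2.2 equiv), LDA (4.5 equiv), THF, 0 °C; 15, −78 → 0 °C; then cold 1 M HCl
Reagents that add atoms: none
Why: Claisen acylation of the terminal carbanion of the acetoacetate dianion by an ester gives the 3,5-dioxo ester, with the dianion in excess because the product is deprotonated as it forms and the low temperature keeping the β-silyloxy ester from eliminating.

Step 10
Reactants: 18 methyl (7R)-7-(tert-butyldimethylsilyloxy)-3,5-dioxooctanoate
Product: 19 4-hydroxy-6-[(2R)-2-(tert-butyldimethylsilyloxy)propyl]-2H-pyran-2-one
Conditions: DBU (1.2 equiv), toluene, 110 °C; then 1 M HCl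
Reagents that add atoms: none
Why: Base-promoted enol lactonisation of a 3,5-dioxo ester to a 4-hydroxy-2-pyranone, driven by expulsion of methanol and formation of the acidic pyranone.

Step 11
Reactants: 13 2,4-dihydroxy-3,5-dimethyl-6-[(2S)-2-(tert-butyldimethylsilyloxy)propyl]benzaldehyde; 19 4-hydroxy-6-[(2R)-2-(tert-butyldimethylsilyloxy)propyl]-2H-pyran-2-one
Product: 21 7-hydroxy-6,8-dimethyl-3-[(5R)-5-(tert-butyldimethylsilyloxy)-3-oxohexanoyl]-5-[(2S)-2-(tert-butyldimethylsilyloxy)propyl]-2H-chromen-2-one, via arylidene pyrandione 20 (not isolated)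
Conditions: piperidine (20 mol %), AcOH (20 mol %), EtOH, 78 °C
Reagents that add atoms: none
Why: Knoevenagel condensation at C3 of the 4-hydroxy-2-pyranone gives arylidene 20, whose ortho-phenol then attacks the pyranone C2 carbonyl and opens that ring, the established lactone-exchange route from salicylaldehydes and 6-alkyl-4-hydroxy-2-pyranones to 3-(3-oxoacyl)coumarins, and neither stereocentre is touched.

Step 12
Reactants: 21 7-hydroxy-6,8-dimethyl-3-[(5R)-5-(tert-butyldimethylsilyloxy)-3-oxohexanoyl]-5-[(2S)-2-(tert-butyldimethylsilyloxy)propyl]-2H-chromen-2-one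
Product: 23 7-hydroxy-5-[(2S)-2-hydroxypropyl]-6,8-dimethyl-3-[(2R)-2-methyl-4-oxo-3,4-dihydro-2H-pyran-6-yl]-2H-chromen-2-one, via dihydroxy diketone 22 (not isolated)
Conditions: HCl (0.5 M in MeOH), 0 °C → rt
Reagents that add atoms: none
Why: Acidic methanolysis removes both silyl ethers, and the freed δ-hydroxy-β-diketone closes as a hemiketal on the coumarin-bound carbonyl and dehydrates to the 2,3-dihydro-4H-pyran-4-one, a standard cyclodehydration in which no C–O bond at either stereocentre is broken, so (R) and (S) are retained.

Compound list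
1 | (S)-propylene oxide [(2S)-2-methyloxirane] | C[C@H]1CO1 | starting material
2 | (2S)-pent-4-en-2-ol | C[C@H](O)CC=C | intermediate
3 | acryloyl chloride | C=CC(Cl)=O | starting material
4 | (2S)-pent-4-en-2-yl prop-2-enoate | C[C@H](OC(=O)C=C)CC=C | intermediate
5 | (S)-parasorbic acid, (6S)-6-methyl-5,6-dihydro-2H-pyran-2-one | C[C@H]1CC=CC(=O)O1 | intermediate
6 | 3-pentanone | CCC(=O)CC | starting material
7 | lithium pent-2-en-3-olate (not isolated; E/Z mixture) | CC=C(CC)O[Li] | intermediate
8 | (6S)-6-methyl-4-(3-oxopentan-2-yl)oxan-2-one, present in the flask as its enolate (not isolated; drawn as the neutral keto lactone) | C[C@H]1CC(C(C)C(=O)CC)CC(=O)O1 | intermediate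
9 | 5-[(2S)-2-hydroxypropyl]-2,4-dimethylcyclohexane-1,3-dione | C[C@H](O)CC1CC(=O)C(C)C(=O)C1C | intermediate
10 | 5-[(2S)-2-(tert-butyldimethylsilyloxy)propyl]-2,4-dimethylcyclohexane-1,3-dione | C[C@H](O[Si](C)(C)C(C)(C)C)CC1CC(=O)C(C)C(=O)C1C | intermediate
11 | 5-[(2S)-2-(tert-butyldimethylsilyloxy)propyl]-2,4-dimethylbenzene-1,3-diol | C[C@H](O[Si](C)(C)C(C)(C)C)Cc1cc(O)c(C)c(O)c1C | intermediate
12 | N-{2,4-dihydroxy-3,5-dimethyl-6-[(2S)-2-(tert-butyldimethylsilyloxy)propyl]benzylidene}-N-methylmethanaminium chloride (not isolated) | C[C@H](O[Si](C)(C)C(C)(C)C)Cc1c(C)c(O)c(C)c(O)c1C=[N+](C)C.[Cl-] | intermediate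
13 | 2,4-dihydroxy-3,5-dimethyl-6-[(2S)-2-(tert-butyldimethylsilyloxy)propyl]benzaldehyde | C[C@H](O[Si](C)(C)C(C)(C)C)Cc1c(C)c(O)c(C)c(O)c1C=O | intermediate
14 | methyl (3R)-3-hydroxybutanoate | C[C@@H](O)CC(=O)OC | starting material
15 | methyl (3R)-3-(tert-butyldimethylsilyloxy)butanoate | C[C@@H](O[Si](C)(C)C(C)(C)C)CC(=O)OC | intermediate
16 | methyl acetoacetate | CC(=O)CC(=O)OC | starting material
17 | dilithium dianion of methyl acetoacetate (not isolated) | [Li]OC(=C)C=C(O[Li])OC | intermediate
18 | methyl (7R)-7-(tert-butyldimethylsilyloxy)-3,5-dioxooctanoate | C[C@@H](O[Si](C)(C)C(C)(C)C)CC(=O)CC(=O)CC(=O)OC | intermediate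
19 | 4-hydroxy-6-[(2R)-2-(tert-butyldimethylsilyloxy)propyl]-2H-pyran-2-one | C[C@@H](O[Si](C)(C)C(C)(C)C)Cc1cc(O)cc(=O)o1 | intermediate
20 | 3-{2,4-dihydroxy-3,5-dimethyl-6-[(2S)-2-(tert-butyldimethylsilyloxy)propyl]benzylidene}-6-[(2R)-2-(tert-butyldimethylsilyloxy)propyl]-2H-pyran-2,4(3H)-dione (not isolated; alkene geometry not fixed) | C[C@@H](O[Si](C)(C)C(C)(C)C)CC1=CC(=O)C(=Cc2c(O)c(C)c(O)c(C)c2C[C@H](C)O[Si](C)(C)C(C)(C)C)C(=O)O1 | intermediate
21 | 7-hydroxy-6,8-dimethyl-3-[(5R)-5-(tert-butyldimethylsilyloxy)-3-oxohexanoyl]-5-[(2S)-2-(tert-butyldimethylsilyloxy)propyl]-2H-chromen-2-one | C[C@H](O[Si](C)(C)C(C)(C)C)Cc1c(C)c(O)c(C)c2oc(=O)c(C(=O)CC(=O)C[C@@H](C)O[Si](C)(C)C(C)(C)C)cc12 | intermediate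
22 | 7-hydroxy-3-[(5R)-5-hydroxy-3-oxohexanoyl]-5-[(2S)-2-hydroxypropyl]-6,8-dimethyl-2H-chromen-2-one (not isolated) | C[C@H](O)Cc1c(C)c(O)c(C)c2oc(=O)c(C(=O)CC(=O)C[C@@H](C)O)cc12 | intermediate
23 | 7-hydroxy-5-[(2S)-2-hydroxypropyl]-6,8-dimethyl-3-[(2R)-2-methyl-4-oxo-3,4-dihydro-2H-pyran-6-yl]-2H-chromen-2-one (CNP0308039.1) | Cc1c(O)c(C)c2oc(=O)c(C3=CC(=O)C[C@@H](C)O3)cc2c1C[C@H](C)O | target

Total step count: 12 (steps 1–7 and 11–12 on the main line, steps 8–10 for the pyranone).
Longest linear sequence: 9 steps, from (S)-propylene oxide 1 through steps 1–7, 11 and 12.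

Steps most likely to fail

Step 4. The enolate may act as a base at the γ-position of the lactone, which opens it irreversibly to sorbate, or the conjugate addition may reverse once KOt-Bu is present, before the Claisen closure takes place. The fallback separates the two bond formations and makes the first one under non-basic conditions. It sets out from 6, which is converted with TMSCl, Et3N and NaI in MeCN into trimethyl(pent-2-en-3-yloxy)silane F1. A Mukaiyama–Michael addition of this silyl enol ether to 5, mediated by TiCl4 in CH2Cl2 at −78 °C, should give after aqueous work-up the keto lactone 8, now isolated. Treatment of 8 with KOt-Bu in THF (0 °C → rt) then effects the Claisen closure alone and comes back to the route at 9.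

Step 6. Hydrogen released on the Pd surface may reduce part of the dione, so that disproportionation to mono-phenols competes, or dehydrogenation at the crowded C4–C5 bond may stall at the temperature needed. The fallback replaces the thermal dehydrogenation by a stepwise enol-ether oxidation near room temperature. It sets out from 10, which with TMSOTf and Et3N in CH2Cl2 at 0 °C should give the bis(trimethylsilyl) dienol ether F2. Saegusa–Ito oxidation of F2 with Pd(OAc)2 in MeCN at rt introduces the missing unsaturation, and the resulting dienone tautomerises to the resorcinol mono(trimethylsilyl) ether F3. Dilute aqueous citric acid in THF removes the aryl silyl group and comes back to the route at 11.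

Step 9. Proton transfer from the enolisable β-silyloxy ester to the dianion, followed by loss of silanolate to a crotonate, may compete with acylation, and the acidic product quenches dianion as it forms. The fallback makes the same carbon–carbon bond by aldol addition and adjusts the oxidation level afterwards. It sets out from 15, which is reduced with DIBAL-H in CH2Cl2 at −78 °C to (3R)-3-(tert-butyldimethylsilyloxy)butanal F4. Addition of dianion 17 to F4 in THF at −78 °C should give methyl (7R)-7-(tert-butyldimethylsilyloxy)-5-hydroxy-3-oxooctanoate F5 as a mixture of C5 epimers. Oxidation of F5 with Dess–Martin periodinane (CH2Cl2, NaHCO3) comes back to the route at 18.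

Further compounds
F1 | step 4 | trimethyl(pent-2-en-3-yloxy)silane (E/Z mixture) | CC=C(CC)O[Si](C)(C)C
F2 | step 6 | 5-[(2S)-2-(tert-butyldimethylsilyloxy)propyl]-4,6-dimethyl-1,3-bis(trimethylsilyloxy)cyclohexa-1,3-diene (numbered so that C1=C2 and C3=C4 are the double bonds; main regioisomer) | C[C@H](O[Si](C)(C)C(C)(C)C)CC1C=C(O[Si](C)(C)C)C(C)=C(O[Si](C)(C)C)C1C
F3 | step 6 | 5-[(2S)-2-(tert-butyldimethylsilyloxy)propyl]-2,4-dimethyl-3-(trimethylsilyloxy)phenol | C[C@H](O[Si](C)(C)C(C)(C)C)Cc1cc(O)c(C)c(O[Si](C)(C)C)c1C
F4 | step 9 | (3R)-3-(tert-butyldimethylsilyloxy)butanal | C[C@@H](O[Si](C)(C)C(C)(C)C)CC=O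
F5 | step 9 | methyl (7R)-7-(tert-butyldimethylsilyloxy)-5-hydroxy-3-oxooctanoate (C5 epimers) | C[C@@H](O[Si](C)(C)C(C)(C)C)CC(O)CC(=O)CC(=O)OC
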